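**Retrosynthetic overview**
- C–S bond last: the thioacetate comes from anti-Markovnikov radical addition of thioacetic acid to a terminal alkene (dec-9-enyl side chain).
- O4–CH3: methylation of the 4-hydroxy-3-methoxy-2-pyrone.
- Key disconnection, C3–OMe: a C–H to C–O exchange at C3 of the 4-hydroxy-2-pyrone (iodonium ylide, then Rh carbenoid O–H insertion into methanol).
- The only ring, the 2-pyrone, is formed first. The O1–C2 bond closes by lactonisation of a 3,5-dioxo ester made from methyl 3-oxopentanoate and methyl undec-10-enoate.

Assumption: lehualide H as drawn has no stereocentre and no stereogenic double bond, so the achiral compound is the target and no stereoselective step is needed.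

**Step 1**
Reactants: 1 methyl 3-oxopentanoate; 2 methyl undec-10-enoate
Product: 5 6-(dec-9-en-1-yl)-4-hydroxy-5-methyl-2H-pyran-2-one, via dianion 3 (not isolated), via triketo ester 4 (not isolated)
Conditions: 1 (2.2 equiv), NaH, THF, 0 °C; n-BuLi, 0 °C; 2 (1.0 equiv), 0 °C → rt; 1 M HCl; crude 4, DBU (1.5 equiv), PhMe, 80 °C; 1 M HCl
Reagents that add atoms: none
Why: The Weiler dianion reacts at its more basic γ-carbon in a crossed Claisen acylation, and DBU then drives enol lactonisation (C5 enol oxygen onto the ester, loss of MeOH) to close O1–C2 of the 2-pyrone; the labile stereocentre of 4 becomes sp2, so no stereochemistry is set.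

**Step 2**
Reactants: 5 6-(dec-9-en-1-yl)-4-hydroxy-5-methyl-2H-pyran-2-one
Product: 7 6-(dec-9-en-1-yl)-4-hydroxy-3-methoxy-5-methyl-2H-pyran-2-one, via iodonium ylide 6 (not isolated)
Conditions: PhI(OAc)2 (1.0 equiv), MeOH (0.05 M), 0 °C → rt, 1 h; then Rh2(OAc)4 (1 mol %), 35 °C, 2 h; NaHCO3 extraction, acidify
Reagents that add atoms: methanol, CO
Why: Proposed new method: one-pot dehydrogenative C3–H to C3–OMe exchange on a 4-hydroxy-2-pyrone. C3 is the only nucleophilic carbon of the vinylogous acid 5, so PhI(OAc)2 condenses there (ligand exchange, loss of 2 AcOH) to give the stabilised iodonium ylide 6, a step known for simple 4-hydroxy-2-pyrones; Rh2(OAc)4 then attacks the ylide carbon and expels PhI to give an acceptor/acceptor Rh carbenoid at C3, solvent methanol (about 500 equiv) traps it as an oxonium ylide, and proton transfer plus enolisation restores the pyrone with the new C3–O bond; the distal alkene (0.05 M) cannot compete with 25 M MeOH, all I(III) is consumed before the electron-rich 7 appears, and ≤35 °C avoids the thermal 1,4-phenyl shift of such ylides; the closest known reaction types are Rh(II)-catalysed O–H insertion of cyclic 2-diazo-1,3-dicarbonyl compounds into alcohols and hypervalent-iodine α-alkoxylation of acyclic β-dicarbonyls; no stereocentre is formed.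

**Step 3**
Reactants: 7 6-(dec-9-en-1-yl)-4-hydroxy-3-methoxy-5-methyl-2H-pyran-2-one
Product: 8 6-(dec-9-en-1-yl)-3,4-dimethoxy-5-methyl-2H-pyran-2-one
Conditions: Me2SO4 (1.3 equiv), K2CO3 (2 equiv), acetone, reflux
Reagents that add atoms: dimethyl sulfate, COS(=O)(=O)OC
Why: Williamson-type O-alkylation of the potassium pyronate; carbonate with dimethyl sulfate in acetone is the standard combination that alkylates the vinylogous carboxylate at O4 (2-pyrone kept) rather than at O2 (4-pyrone), and the alkene is inert.

**Step 4**
Reactants: 8 6-(dec-9-en-1-yl)-3,4-dimethoxy-5-methyl-2H-pyran-2-one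
Product: 9 lehualide H, S-[10-(3,4-dimethoxy-5-methyl-2-oxo-2H-pyran-6-yl)decyl] ethanethioate
Conditions: AcSH (3 equiv), AIBN (10 mol %), degassed PhMe, 75 °C
Reagents that add atoms: thioacetic acid, CC(=O)S
Why: Radical thiol-ene reaction (anti-Markovnikov hydrothiolation): the acetylthiyl radical adds to the terminal carbon and the secondary radical abstracts H from AcSH; the fully substituted pyrone is inert, and placing this step last keeps the labile thioester away from all bases.

**Compound list**
1 | methyl 3-oxopentanoate | CCC(=O)CC(=O)OC | starting material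
2 | methyl undec-10-enoate | C=CCCCCCCCCC(=O)OC | starting material
3 | sodium lithium 1-methoxypenta-1,3-diene-1,3-bis(olate) (dianion of 1) | CC=C([O-])C=C([O-])OC.[Na+].[Li+] | intermediate
4 | methyl 4-methyl-3,5-dioxopentadec-14-enoate (racemic, configurationally labile) | COC(=O)CC(=O)C(C)C(=O)CCCCCCCCC=C | intermediate
5 | 6-(dec-9-en-1-yl)-4-hydroxy-5-methyl-2H-pyran-2-one | Cc1c(O)cc(=O)oc1CCCCCCCCC=C | intermediate
6 | 6-(dec-9-en-1-yl)-5-methyl-2-oxo-3-(phenyliodonio)-2H-pyran-4-olate | Cc1c([O-])c([I+]c2ccccc2)c(=O)oc1CCCCCCCCC=C | intermediate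
7 | 6-(dec-9-en-1-yl)-4-hydroxy-3-methoxy-5-methyl-2H-pyran-2-one | COc1c(O)c(C)c(CCCCCCCCC=C)oc1=O | intermediate
8 | 6-(dec-9-en-1-yl)-3,4-dimethoxy-5-methyl-2H-pyran-2-one | COc1c(C)c(CCCCCCCCC=C)oc(=O)c1OC | intermediate
9 | lehualide H | COc1c(C)c(CCCCCCCCCCSC(C)=O)oc(=O)c1OC | target

**Total step count:** 4. **Longest linear sequence:** 4.

**Steps most likely to fail**

Step 2 (the proposed new step). The carbenoid may take other paths (phenyl shift, Wolff-type ring contraction, acetate capture), or the ylide may not turn over. The fallback uses known chemistry and installs the methoxy group before the ring is made. It sets out from 2. Methyl methoxyacetate is deprotonated with LDA (THF, −78 °C) and acylated with propionyl chloride in a crossed Claisen reaction to give methyl 2-methoxy-3-oxopentanoate F3. The dianion of F3 (2 equiv LDA) is acylated with 2 to give methyl 2-methoxy-4-methyl-3,5-dioxopentadec-14-enoate F4. DBU in hot toluene lactonises F4, and the fallback rejoins the route at 7.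

Step 1. Dianion 3 may act as a base towards the enolisable ester 2, which would give low conversion. The fallback replaces acylation with aldol addition and oxidation. It sets out from 2 and from dianion 3. DIBAL-H (CH2Cl2, −78 °C) reduces 2 to undec-10-enal F1, which is also sold as such. Dianion 3 adds to F1 at −78 °C to give methyl 5-hydroxy-4-methyl-3-oxopentadec-14-enoate F2, a diastereomer mixture of no consequence. Dess–Martin periodinane oxidises F2, and the fallback rejoins the route at triketo ester 4.

Step 3. O4 of 7 is flanked by OMe and Me, so some methylation at O2 could give the 2,3-dimethoxy-4-pyrone isomer. The fallback reverses the order of the two C–O bond formations. It sets out from 5. Methylating 5, whose C3 is still unsubstituted (Me2SO4, K2CO3, acetone), gives 6-(dec-9-en-1-yl)-4-methoxy-5-methyl-2H-pyran-2-one F5. NBS in MeCN in the dark brominates the enol-ether carbon to give 3-bromo-6-(dec-9-en-1-yl)-4-methoxy-5-methyl-2H-pyran-2-one F6. Pd-catalysed C–O coupling with methanol (tBuBrettPhos Pd G3, Cs2CO3, dioxane/MeOH, 50 °C) replaces Br by OMe, and the fallback rejoins the route at 8.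

**Further compounds**
F1 | step 1 | undec-10-enal | C=CCCCCCCCCC=O
F2 | step 1 | methyl 5-hydroxy-4-methyl-3-oxopentadec-14-enoate (diastereomer mixture) | COC(=O)CC(=O)C(C)C(O)CCCCCCCCC=C
F3 | step 2 | methyl 2-methoxy-3-oxopentanoate (racemic) | CCC(=O)C(OC)C(=O)OC
F4 | step 2 | methyl 2-methoxy-4-methyl-3,5-dioxopentadec-14-enoate (stereoisomer mixture, labile) | COC(=O)C(OC)C(=O)C(C)C(=O)CCCCCCCCC=C
F5 | step 3 | 6-(dec-9-en-1-yl)-4-methoxy-5-methyl-2H-pyran-2-one | COc1cc(=O)oc(CCCCCCCCC=C)c1C
F6 | step 3 | 3-bromo-6-(dec-9-en-1-yl)-4-methoxy-5-methyl-2H-pyran-2-one | COc1c(Br)c(=O)oc(CCCCCCCCC=C)c1C
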